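**Plan**

- Numbering follows the ring SMILES: C1 carries the exocyclic CH2, C15 is the one-carbon bridge, ring A = C8–C13, ring B = C5–C8 plus C13–C15, ring C = C1–C5 plus C14 and C15, side chain C16–C20. The C6–C7 bond lies between two allylic triads, C4=C5–C6 and C7–C8=C9. C6 can therefore be the γ-terminus of an allylsilane on C4 and C7 the β-carbon of a C9 enone, so one bond closes ring B and leaves the alkene at the bridgehead C4=C5.
- Retrosynthesis: remove the C1 methylene (Wittig) and the C9 methyl (enol triflate coupling), open ring B at C6–C7, open ring C at C4=C5 (metathesis) and C1–C2 (Grignard), cut C13–C14 (Mukaiyama–Michael) to a 4-substituted cyclohexenone and a methylene lactone, and take ring A back to (S)-citronellal and methyl vinyl ketone.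
- Forward: ring A by organocatalytic annulation, side-chain oxidation, C13–C14 union, ring C by metathesis, allylsilane and exocyclic enone, ring B in the key step, then C9 methyl, C1 methylene and deprotection.
- Stereochemistry: C16 from citronellal; C12 from the prolinol ether catalyst; C13 (anti to the C12 substituent) and C14 (open transition state) from the Michael step; the E side-chain alkene from the SeO2 oxidation. C1 and C4 are temporary centres (Felkin addition, ligand-controlled silylation) that vanish later.

Key step: step 15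

Remark: C1 is carried as the silyl ether of the Felkin alcohol (oxygen cis to C13 on ring C); this centre is erased in step 19 and the ring closure is assumed not to depend on it.
Remark: lactol 13 is an anomeric mixture and is used as such.
Remark: in step 12 the antipode of the carbene ligand that directs silicon to the C4 face anti to the C14 substituent is assumed to be found with both antipodes in hand.

Step 1
Reactants: 1 (S)-citronellal; 2 methyl vinyl ketone
Product: 4 (4S)-4-[(2S)-6-methylhept-5-en-2-yl]cyclohex-2-en-1-one, via keto aldehyde 3 (not isolated)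
Conditions: (S)-2-[methoxy(diphenyl)methyl]pyrrolidine (5 mol %), ethyl 3,4-dihydroxybenzoate (20 mol %), neat, 4 °C; then LiOH (cat.), i-PrOH, rt
Reagents that add atoms: none
Why: Enamine-catalysed Michael addition to 2 followed by base-induced intramolecular aldol condensation (organocatalytic Robinson-type annulation); the (S)-prolinol ether shields one face of the E-enamine so that C12 is set S under catalyst control, and C16 is carried over from 1.

Step 2
Reactants: 4 (4S)-4-[(2S)-6-methylhept-5-en-2-yl]cyclohex-2-en-1-one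
Product: 5 (4S)-4-[(2S,5E)-7-hydroxy-6-methylhept-5-en-2-yl]cyclohex-2-en-1-one
Conditions: SeO2 (cat.), t-BuOOH, CH2Cl2, 0 °C → rt
Reagents that add atoms: tert-butyl hydroperoxide CC(C)(C)OO (oxygen relayed by catalytic selenium dioxide O=[Se]=O)
Why: Riley allylic oxidation (ene reaction then [2,3]-sigmatropic shift) selects the E-methyl group of the trisubstituted alkene and should give the E allylic alcohol, while the electron-poor enone alkene is inert.

Step 3
Reactants: 5 allylic alcohol
Product: 6 tert-butyldiphenylsilyl ether of 5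
Conditions: t-BuPh2SiCl, imidazole, DMF, rt
Reagents that add atoms: tert-butyl(chloro)diphenylsilane CC(C)(C)[Si](Cl)(c1ccccc1)c1ccccc1
Why: Standard silylation of the primary allylic alcohol; this robust ether has to last to step 21.

Step 4
Reactants: 7 2-methylidenepropane-1,3-diol; 8 triethyl orthoacetate
Product: 10 5-methylideneoxan-2-one, via hydroxy ester 9 (not isolated)
Conditions: 8 (1.05 equiv), EtCO2H (cat.), 140 °C, ethanol distilled off
Reagents that add atoms: none
Why: Johnson–Claisen rearrangement of the mixed ketene acetal formed from one hydroxyl, after which the δ-hydroxy ester lactonises; limiting the orthoester keeps the second hydroxyl from rearranging as well.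

Step 5
Reactants: 10 5-methylideneoxan-2-one
Product: 11 cyclic ketene silyl acetal of 10
Conditions: LiN(i-Pr)2, THF, −78 °C; t-BuMe2SiCl, DMPU, −78 → 0 °C
Reagents that add atoms: tert-butyl(chloro)dimethylsilane CC(C)(C)[Si](C)(C)Cl
Why: Kinetic enolisation at the lactone α-carbon (C14) and O-silylation give the ketene silyl acetal, whose geometry is fixed by the ring.

Step 6
Reactants: 6 ring A enone; 11 cyclic ketene silyl acetal
Product: 12 Michael adduct (ring A C8=C9 silyl enol ether bearing the lactone at C13)
Conditions: 11 (1.5 equiv), t-BuMe2SiOTf (5 mol %), CH2Cl2, −78 °C; Et3N quench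
Reagents that add atoms: none
Why: Mukaiyama–Michael addition with silyl transfer: C13 should form anti to the C12 side chain by axial attack on the 4-substituted enone, C14 through an open antiperiplanar transition state (C1 anti to C8, the C14 hydrogen over ring A), and the ring A enolate is stored regiospecifically as the C8=C9 silyl enol ether.

Step 7
Reactants: 12 Michael adduct
Product: 13 lactol (both anomers at C1)
Conditions: i-Bu2AlH (1.1 equiv), CH2Cl2, −78 °C; aqueous tartrate work-up
Reagents that add atoms: none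
Why: Partial reduction of the δ-lactone stops at the aluminium hemiacetal at low temperature; the enol silyl ether and the alkenes are untouched.

Step 8
Reactants: 13 lactol; 14 but-3-en-1-ylmagnesium bromide
Product: 15 diol (C1 secondary alcohol with the C2–C4 butenyl chain, C6 primary allylic alcohol)
Conditions: 14 (4 equiv), THF, −20 °C → rt; aq. NH4Cl
Reagents that add atoms: none
Why: Grignard addition to the hydroxy aldehyde in equilibrium with the lactol installs C2–C4 and frees the C6 alcohol; the Felkin–Anh mode (attack anti to the C13 branch) should give the C1 alcohol that ends up cis to C13 on ring C.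

Step 9
Reactants: 15 diol
Product: 16 C6 diethyl phosphate
Conditions: (EtO)2P(O)Cl (1.1 equiv), pyridine, DMAP (cat.), CH2Cl2, 0 °C
Reagents that add atoms: diethyl chlorophosphate CCOP(=O)(Cl)OCC
Why: Chemoselective phosphorylation of the primary allylic alcohol over the hindered secondary one provides the leaving group for step 12.

Step 10
Reactants: 16 hydroxy phosphate
Product: 17 C1 triethylsilyl ether
Conditions: Et3SiOTf, 2,6-lutidine, CH2Cl2, −78 °C
Reagents that add atoms: triethylsilyl trifluoromethanesulfonate CC[Si](CC)(CC)OS(=O)(=O)C(F)(F)F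
Why: Silylation masks the C1 oxygen through the key step; base-buffered low-temperature conditions spare the enol silyl ether and the phosphate.

Step 11
Reactants: 17 diene
Product: 18 ring C cycloheptene (C4=C5, C6 phosphate)
Conditions: second-generation Grubbs catalyst (H2IMes)(PCy3)Cl2Ru=CHPh (5 mol %), CH2Cl2 (0.005 M), 40 °C
Reagents that add atoms: none
Why: Ring-closing metathesis between the terminal vinyl group and the 1,1-disubstituted alkene closes the seven-membered ring C with loss of ethene; the trisubstituted enol ether and side-chain alkenes are too hindered to compete.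

Step 12
Reactants: 18 allylic phosphate; 19 (dimethylphenylsilyl)boronic acid pinacol ester
Product: 20 allylsilane (C5=C6 exocyclic, C4–SiMe2Ph trans to the C14 substituent)
Conditions: CuCl (5 mol %), chiral 4,5-diphenylimidazolinium chloride as N-heterocyclic carbene precursor (6 mol %), NaOMe (1.5 equiv), THF, 0 °C
Reagents that add atoms: none
Why: Copper-catalysed γ-selective (SN2') allylic substitution by the silyl nucleophile released from the Si–B reagent moves the alkene to C5=C6 and places silicon on C4; the face is chosen by the chiral carbene ligand so that silicon lies trans to the C14 substituent.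

Step 13
Reactants: 20 allylsilane
Product: 22 Mannich base (C9 ketone with C8–CH2NMe2), via lithium enolate 21 (not isolated)
Conditions: MeLi (1.1 equiv), THF, 0 °C → rt; then Me2N=CH2 I, −78 → 0 °C
Reagents that add atoms: N,N-dimethylmethyleneiminium iodide C=[N+](C)C.[I-]
Why: Methyllithium cleaves only the enol Si–O bond, and the regiodefined lithium enolate is aminomethylated at C8 (Mannich reaction) far faster than the allylsilane could react; the new C8 centre (substituent trans to C14) is transient.

Step 14
Reactants: 22 Mannich base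
Product: 24 exocyclic enone C7=C8–C9=O (key precursor), via ammonium iodide 23 (not isolated)
Conditions: MeI, Et2O, rt; then NaHCO3, CH2Cl2/H2O, rt; used at once
Reagents that add atoms: none
Why: N-Methylation and E1cB elimination of trimethylamine unmask the α-methylene ketone under conditions that leave the allylsilane intact.

Step 15
Reactants: 24 exocyclic enone with ring C allylsilane
Product: 25 tricyclic C9 dimethylphenylsilyl enol ether with the C4=C5 bridgehead alkene
Conditions: Tf2NH (5 mol %), CH2Cl2 (0.01 M), −78 → −40 °C; Et3N quench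
Reagents that add atoms: none
Why: The acid is converted in the flask into Me2PhSiNTf2, which silylates the C9 carbonyl oxygen so that C7 becomes the terminus of a silyloxyallyl cation; C6 attacks C7, the C4–Si bond stabilises the charge developing at C5 and then breaks, and the released silyl cation carries the chain. The closest known reaction type is the intramolecular Hosomi–Sakurai conjugate addition of allylsilanes to enones, which is established for seven-membered rings. Ring B (C5, C6, C7, C8, C13, C14, C15) closes in a 7-endo-trig sense at the enone C7=C8. No stereocentre is created: C12, C13 and C14 are already in place and C4 becomes trigonal. The step needs C6, not C4 or the C1 oxygen, to bond to C7, and an anti SE2' geometry: silicon on C4 dictates γ-attack, and its position trans to the C14 tether lets C7 reach the face of C5=C6 opposite to silicon. The C1 oxygen is a silyl ether whose O-addition is reversible, and leaving C1 without its methylene removes the only other alkene that could close a six-membered ring.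

Step 16
Reactants: 25 silyl enol ether
Product: 27 C9 enol triflate, via lithium enolate 26 (not isolated)
Conditions: MeLi (1.05 equiv), THF, 0 °C; then PhNTf2, −78 → 0 °C; aq. NH4Cl
Reagents that add atoms: N-phenylbis(trifluoromethanesulfonimide) O=S(=O)(N(c1ccccc1)S(=O)(=O)C(F)(F)F)C(F)(F)F
Why: Methyllithium regenerates the tetrasubstituted C8=C9 enolate from the silyl enol ether without loss of regiochemistry, and O-sulfonylation gives the enol triflate.

Step 17
Reactants: 27 enol triflate
Product: 28 C9 methyl compound (C8=C9 tetrasubstituted alkene)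
Conditions: MeMgBr, Fe(acac)3 (5 mol %), THF/NMP, −20 → 0 °C
Reagents that add atoms: methylmagnesium bromide C[Mg]Br
Why: Iron-catalysed cross-coupling of the enol triflate with the methyl Grignard reagent installs the C9 methyl group and keeps the alkene at C8=C9.

Step 18
Reactants: 28 triethylsilyl ether
Product: 29 C1 alcohol
Conditions: PPTS (cat.), MeOH/CH2Cl2, 0 °C
Reagents that add atoms: none
Why: Mild acid-catalysed methanolysis removes the secondary triethylsilyl ether and leaves the primary tert-butyldiphenylsilyl ether in place.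

Step 19
Reactants: 29 C1 alcohol
Product: 30 C1 ketone
Conditions: Dess–Martin periodinane, CH2Cl2, rt
Reagents that add atoms: none
Why: Dess–Martin oxidation converts the secondary alcohol to the ketone under neutral conditions that do not touch the alkenes.

Step 20
Reactants: 30 C1 ketone
Product: 31 tert-butyldiphenylsilyl ether of the target
Conditions: Ph3PCH3Br, KOt-Bu, THF, 0 °C → rt
Reagents that add atoms: methyltriphenylphosphonium bromide C[P+](c1ccccc1)(c1ccccc1)c1ccccc1.[Br-] (as its ylide C=P(c1ccccc1)(c1ccccc1)c1ccccc1)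
Why: Wittig methylenation installs the exocyclic C1 methylene; C14 is a bridgehead whose enolisation is disfavoured, so its configuration should hold.

Step 21
Reactants: 31 silyl ether
Product: 32 target CNP0289180.1
Conditions: Bu4NF, THF, 0 °C → rt
Reagents that add atoms: none
Why: Fluoride cleavage of the silyl ether liberates the allylic alcohol under conditions harmless to the triene.

**Compound list**

1 | (S)-citronellal, (3S)-3,7-dimethyloct-6-enal | O=CC[C@@H](C)CCC=C(C)C | starting material
2 | methyl vinyl ketone | CC(=O)C=C | starting material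
3 | (2S,3S)-3,7-dimethyl-2-(3-oxobutyl)oct-6-enal | CC(=O)CC[C@H](C=O)[C@@H](C)CCC=C(C)C | intermediate
4 | (4S)-4-[(2S)-6-methylhept-5-en-2-yl]cyclohex-2-en-1-one | O=C1C=C[C@H]([C@@H](C)CCC=C(C)C)CC1 | intermediate
5 | (4S)-4-[(2S,5E)-7-hydroxy-6-methylhept-5-en-2-yl]cyclohex-2-en-1-one | O=C1C=C[C@H]([C@@H](C)CC/C=C(\C)CO)CC1 | intermediate
6 | (4S)-4-[(2S,5E)-7-{[tert-butyl(diphenyl)silyl]oxy}-6-methylhept-5-en-2-yl]cyclohex-2-en-1-one | O=C1C=C[C@H]([C@@H](C)CC/C=C(\C)CO[Si](c2ccccc2)(c2ccccc2)C(C)(C)C)CC1 | intermediate
7 | 2-methylidenepropane-1,3-diol | C=C(CO)CO | starting material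
8 | triethyl orthoacetate | CCOC(C)(OCC)OCC | starting material
9 | ethyl 4-(hydroxymethyl)pent-4-enoate | CCOC(=O)CCC(=C)CO | intermediate
10 | 5-methylideneoxan-2-one (supplies C1, C14, C15, C5, C6) | C=C1CCC(=O)OC1 | intermediate
11 | tert-butyl(dimethyl)[(3-methylidene-3,4-dihydro-2H-pyran-6-yl)oxy]silane | C=C1CC=C(O[Si](C)(C)C(C)(C)C)OC1 | intermediate
12 | Michael adduct: ring A as C8=C9 tert-butyldimethylsilyl enol ether, C13 bonded to the lactone α-carbon C14; C12, C13, C14, C16 as in the target | C1=C(O[Si](C)(C)C(C)(C)C)CC[C@@H]([C@@H](C)CC/C=C(\C)CO[Si](c2ccccc2)(c2ccccc2)C(C)(C)C)[C@@H]1[C@@H]1CC(=C)COC1=O | intermediate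
13 | lactol of 12 (C1 hemiacetal, both anomers) | C1=C(O[Si](C)(C)C(C)(C)C)CC[C@@H]([C@@H](C)CC/C=C(\C)CO[Si](c2ccccc2)(c2ccccc2)C(C)(C)C)[C@@H]1[C@@H]1CC(=C)COC1O | intermediate
14 | but-3-en-1-ylmagnesium bromide | C=CCC[Mg]Br | starting material
15 | diol: (1S) C1 carbinol carrying the but-3-enyl chain, C6 primary alcohol on the C5 methylidene unit | C1=C(O[Si](C)(C)C(C)(C)C)CC[C@@H]([C@@H](C)CC/C=C(\C)CO[Si](c2ccccc2)(c2ccccc2)C(C)(C)C)[C@@H]1[C@H](CC(=C)CO)[C@@H](O)CCC=C | intermediate
16 | C6 diethyl phosphate of 15 | C1=C(O[Si](C)(C)C(C)(C)C)CC[C@@H]([C@@H](C)CC/C=C(\C)CO[Si](c2ccccc2)(c2ccccc2)C(C)(C)C)[C@@H]1[C@H](CC(=C)COP(=O)(OCC)OCC)[C@@H](O)CCC=C | intermediate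
17 | C1 triethylsilyl ether of 16 | C1=C(O[Si](C)(C)C(C)(C)C)CC[C@@H]([C@@H](C)CC/C=C(\C)CO[Si](c2ccccc2)(c2ccccc2)C(C)(C)C)[C@@H]1[C@H](CC(=C)COP(=O)(OCC)OCC)[C@@H](O[Si](CC)(CC)CC)CCC=C | intermediate
18 | ring C cycloheptene: C4=C5, C6 diethyl phosphate, C1–OSiEt3 cis to C13 | C1=C(O[Si](C)(C)C(C)(C)C)CC[C@@H]([C@@H](C)CC/C=C(\C)CO[Si](c2ccccc2)(c2ccccc2)C(C)(C)C)[C@@H]1[C@@H]1CC(COP(=O)(OCC)OCC)=CCC[C@@H]1O[Si](CC)(CC)CC | intermediate
19 | (dimethylphenylsilyl)boronic acid pinacol ester | CC1(C)OB([Si](C)(C)c2ccccc2)OC1(C)C | starting material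
20 | allylsilane: C5=C6 exocyclic methylene, C4–SiMe2Ph trans to the C14 substituent | C1=C(O[Si](C)(C)C(C)(C)C)CC[C@@H]([C@@H](C)CC/C=C(\C)CO[Si](c2ccccc2)(c2ccccc2)C(C)(C)C)[C@@H]1[C@@H]1CC(=C)[C@@H]([Si](C)(C)c2ccccc2)CC[C@@H]1O[Si](CC)(CC)CC | intermediate
21 | lithium enolate C8=C9–OLi of the ring A ketone | C1=C(O[Li])CC[C@@H]([C@@H](C)CC/C=C(\C)CO[Si](c2ccccc2)(c2ccccc2)C(C)(C)C)[C@@H]1[C@@H]1CC(=C)[C@@H]([Si](C)(C)c2ccccc2)CC[C@@H]1O[Si](CC)(CC)CC | intermediate
22 | Mannich base: C9 ketone, C8–CH2NMe2 trans to C14 | CN(C)C[C@H]1C(=O)CC[C@@H]([C@@H](C)CC/C=C(\C)CO[Si](c2ccccc2)(c2ccccc2)C(C)(C)C)[C@@H]1[C@@H]1CC(=C)[C@@H]([Si](C)(C)c2ccccc2)CC[C@@H]1O[Si](CC)(CC)CC | intermediate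
23 | trimethylammonium iodide of 22 | C[N+](C)(C)C[C@H]1C(=O)CC[C@@H]([C@@H](C)CC/C=C(\C)CO[Si](c2ccccc2)(c2ccccc2)C(C)(C)C)[C@@H]1[C@@H]1CC(=C)[C@@H]([Si](C)(C)c2ccccc2)CC[C@@H]1O[Si](CC)(CC)CC.[I-] | intermediate
24 | key precursor: ring A exocyclic enone C7=C8–C9=O joined at C13 to the ring C allylsilane | C=C1C(=O)CC[C@@H]([C@@H](C)CC/C=C(\C)CO[Si](c2ccccc2)(c2ccccc2)C(C)(C)C)[C@@H]1[C@@H]1CC(=C)[C@@H]([Si](C)(C)c2ccccc2)CC[C@@H]1O[Si](CC)(CC)CC | intermediate
25 | key product: tricycle with C9 dimethylphenylsilyl enol ether (C8=C9), C4=C5 bridgehead alkene, C1–OSiEt3 | CC[Si](CC)(CC)O[C@H]1CCC=C2CCC3=C(O[Si](C)(C)c4ccccc4)CC[C@@H]([C@@H](C)CC/C=C(\C)CO[Si](c4ccccc4)(c4ccccc4)C(C)(C)C)[C@@H]3[C@@H]1C2 | intermediate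
26 | lithium enolate of the tricyclic C9 ketone | CC[Si](CC)(CC)O[C@H]1CCC=C2CCC3=C(O[Li])CC[C@@H]([C@@H](C)CC/C=C(\C)CO[Si](c4ccccc4)(c4ccccc4)C(C)(C)C)[C@@H]3[C@@H]1C2 | intermediate
27 | C9 enol triflate | CC[Si](CC)(CC)O[C@H]1CCC=C2CCC3=C(OS(=O)(=O)C(F)(F)F)CC[C@@H]([C@@H](C)CC/C=C(\C)CO[Si](c4ccccc4)(c4ccccc4)C(C)(C)C)[C@@H]3[C@@H]1C2 | intermediate
28 | C9 methyl compound with C1–OSiEt3 | CC[Si](CC)(CC)O[C@H]1CCC=C2CCC3=C(C)CC[C@@H]([C@@H](C)CC/C=C(\C)CO[Si](c4ccccc4)(c4ccccc4)C(C)(C)C)[C@@H]3[C@@H]1C2 | intermediate
29 | C1 alcohol | O[C@H]1CCC=C2CCC3=C(C)CC[C@@H]([C@@H](C)CC/C=C(\C)CO[Si](c4ccccc4)(c4ccccc4)C(C)(C)C)[C@@H]3[C@@H]1C2 | intermediate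
30 | C1 ketone | O=C1CCC=C2CCC3=C(C)CC[C@@H]([C@@H](C)CC/C=C(\C)CO[Si](c4ccccc4)(c4ccccc4)C(C)(C)C)[C@@H]3[C@@H]1C2 | intermediate
31 | tert-butyldiphenylsilyl ether of the target | C=C1CCC=C2CCC3=C(C)CC[C@@H]([C@@H](C)CC/C=C(\C)CO[Si](c4ccccc4)(c4ccccc4)C(C)(C)C)[C@@H]3[C@@H]1C2 | intermediate
32 | CNP0289180.1 | C=C1CCC=C2CCC3=C(C)CC[C@@H]([C@@H](C)CC/C=C(\C)CO)[C@@H]3[C@@H]1C2 | target

**Step count and risks**

Total: 21 steps. Longest linear sequence: 19 steps (steps 1–3 and 6–21, from (S)-citronellal).

Steps most likely to fail: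

Step 12. The silylcopper species may enter the wrong face of C4 if the substrate overrides the ligand, may attack C6 instead of C4, and the methoxide may erode the enol silyl ether. The fallback replaces external catalyst control by a leaving group that delivers the silyl group itself. It sets out from diol 15: phenyl isocyanate acylates the primary allylic alcohol to the N-phenylcarbamate F1, Et3SiOTf and 2,6-lutidine give the triethylsilyl ether F2, and ring-closing metathesis as in step 11 gives the ring C carbamate F3. Deprotonation of the carbamate N–H with n-BuLi, complexation with CuI·2PPh3 and addition of Me2PhSiLi then transfer silicon from the copper bound to the carbamate to C4 in a regiospecific syn-SN2' displacement. This returns to the route at allylsilane 20. Any C4 epimer that still forms can be used in the anionic closure described for step 15, which does not depend on C4.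

Step 15. Protodesilylation, reversible O-addition of the C1 silyl ether or dimerisation of the α-methylene ketone may outrun the seven-membered closure. The fallback changes the closure from cationic to anionic and sets out from enone 24. Bu4N[Ph3SiF2] in THF/DMF at −40 °C attacks the allylic silicon; the allyl anion equivalent adds through C6 to C7 and gives the tetrabutylammonium enolate F4, which is trapped in the same flask with PhNTf2. This returns to the route at enol triflate 27 and bypasses 25 and 26.

Step 6. The open transition state may show poor topicity at C14, so that the C14 epimer of 12 is formed alongside. The fallback uses a metal-bridged closed transition state in place of the open Lewis-acid one and sets out from lactone 10 and enone 6. LiN(i-Pr)2 in THF at −78 °C converts 10 into the lithium enolate F5; enone 6 is added and the mixture is warmed to −40 °C so that any 1,2-adduct reverts and the 1,4-adduct, the ring A lithium enolate F6, accumulates. Trapping with t-BuMe2SiCl and DMPU returns to the route at adduct 12.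

Further compounds
F1 | step 12 | N-phenylcarbamate of the C6 alcohol of diol 15 | C1=C(O[Si](C)(C)C(C)(C)C)CC[C@@H]([C@@H](C)CC/C=C(\C)CO[Si](c2ccccc2)(c2ccccc2)C(C)(C)C)[C@@H]1[C@H](CC(=C)COC(=O)Nc2ccccc2)[C@@H](O)CCC=C
F2 | step 12 | C1 triethylsilyl ether of F1 | C1=C(O[Si](C)(C)C(C)(C)C)CC[C@@H]([C@@H](C)CC/C=C(\C)CO[Si](c2ccccc2)(c2ccccc2)C(C)(C)C)[C@@H]1[C@H](CC(=C)COC(=O)Nc2ccccc2)[C@@H](O[Si](CC)(CC)CC)CCC=C
F3 | step 12 | ring C cycloheptene with C6 N-phenylcarbamate | C1=C(O[Si](C)(C)C(C)(C)C)CC[C@@H]([C@@H](C)CC/C=C(\C)CO[Si](c2ccccc2)(c2ccccc2)C(C)(C)C)[C@@H]1[C@@H]1CC(COC(=O)Nc2ccccc2)=CCC[C@@H]1O[Si](CC)(CC)CC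
F4 | step 15 | tetrabutylammonium enolate of the tricyclic C9 ketone | CC[Si](CC)(CC)O[C@H]1CCC=C2CCC3=C([O-])CC[C@@H]([C@@H](C)CC/C=C(\C)CO[Si](c4ccccc4)(c4ccccc4)C(C)(C)C)[C@@H]3[C@@H]1C2.CCCC[N+](CCCC)(CCCC)CCCC
F5 | step 6 | lithium enolate of lactone 10 | C=C1CC=C(O[Li])OC1
F6 | step 6 | ring A lithium enolate of the Michael adduct | C1=C(O[Li])CC[C@@H]([C@@H](C)CC/C=C(\C)CO[Si](c2ccccc2)(c2ccccc2)C(C)(C)C)[C@@H]1[C@@H]1CC(=C)COC1=O
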